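## Retrosynthetic overview

- Feature: in the bicyclo[2.2.2]oct-5-ene-2,3-dione core (bridgeheads C1 and C4, dione C2/C3, alkene C5=C6, aryl on C7, CO2H on C8) the acrylate carbon on C5 is joined to C8 by the path C8–C(=O)–O–CH2–C5, which with C4 makes a six-membered ring. A propargyl ester on C8 can therefore lay its alkyne across C4 and C1.
- Key disconnection: C4–C5 and C1–C6 by intramolecular Diels–Alder reaction of the 2,3-bis(silyloxy)cyclohexa-1,3-diene 8 with its C8 propargyl ester, giving tricyclic lactone 9.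
- Diene 8 comes from the meso Diels–Alder adduct of a 2,3-bis(silyloxy)butadiene and maleic anhydride: enantioselective opening with propargyl alcohol, Br2 oxidation of the ene-diol ether to the dione, exhaustive silylation.
- After the key step: alkoxide opens the lactone and epimerises C8; the C7 CO2H is exchanged for aryl by nickel-catalysed decarboxylative coupling; C5–CH2OH goes to the enal and is olefinated with a danshensu phosphonoacetate; ene-diol ether to dione; acidolysis of all 4-methoxybenzyl (PMB) groups.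
- Ring order: cyclohexene (step 2); bicyclo[2.2.2]octadiene and δ-lactone together (step 6); lactone reopened (step 7).

Key step: step 6

Remark: quinine is assumed to open anhydride 4 in the sense known for cis-cyclohex-4-ene-1,2-dicarboxylic anhydride (ester on the (R) carbon); if the hemiester proves antipodal, quinidine is used instead.

## Route

Step 1
Reactants: 1 2,3-butanedione
Product: 2 2,3-bis(tert-butyldimethylsilyloxy)buta-1,3-diene
Conditions: TBSOTf (2.2 equiv), Et3N (3 equiv), CH2Cl2, 0 °C → rt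
Reagents that add atoms: tert-butyldimethylsilyl triflate, CC(C)(C)[Si](C)(C)OS(=O)(=O)C(F)(F)F
Why: Double soft enolisation and O-silylation of the 1,2-diketone with silyl triflate and amine is the standard route to 2,3-bis(silyloxy)butadienes, and no stereocentre is formed.

Step 2
Reactants: 2 2,3-bis(tert-butyldimethylsilyloxy)buta-1,3-diene; 3 maleic anhydride
Product: 4 meso-cis-4,5-bis(tert-butyldimethylsilyloxy)cyclohex-4-ene-1,2-dicarboxylic anhydride
Conditions: PhMe, 80 °C
Reagents that add atoms: none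
Why: Normal-demand Diels–Alder reaction of the electron-rich diene with maleic anhydride, in which suprafacial addition keeps the two carbonyl-bearing carbons cis, so the adduct is meso.

Step 3
Reactants: 4 meso anhydride; 5 propargyl alcohol
Product: 6 (1S,2R)-4,5-bis(tert-butyldimethylsilyloxy)-2-(prop-2-ynyloxycarbonyl)cyclohex-4-ene-1-carboxylic acid (cis hemiester)
Conditions: quinine (1.1 equiv), 5 (3 equiv), PhMe, −55 °C; cold aq. citric acid work-up
Reagents that add atoms: none
Why: Cinchona-alkaloid-mediated enantioselective alcoholysis of a meso anhydride, in which quinine directs the alcohol to one enantiotopic carbonyl and so sets both stereocentres, (R) at the ester carbon and (S) at the acid carbon.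

Step 4
Reactants: 6 cis hemiester
Product: 7 (1S,2R)-4,5-dioxo-2-(prop-2-ynyloxycarbonyl)cyclohexane-1-carboxylic acid (drawn as the diketone, expected to be largely enolised)
Conditions: Br2 (1.0 equiv), CH2Cl2, −78 → 0 °C; aq. Na2S2O3; used crude under argon
Reagents that add atoms: none
Why: Bromine oxidation of a 1,2-bis(silyloxy)alkene to the 1,2-diketone, as used on acyloin-derived bis(silyl) ene-diols, proceeds by bromination of the very electron-rich alkene and loss of two silyl bromides, while the terminal alkyne is inert at −78 °C and the two stereocentres are not touched.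

Step 5
Reactants: 7 dione acid
Product: 8 1-prop-2-ynyl 2-triisopropylsilyl (1R,2S)-4,5-bis(triisopropylsilyloxy)cyclohexa-3,5-diene-1,2-dicarboxylate (cis)
Conditions: iPr3SiOTf (3.3 equiv), Et3N (5 equiv), CH2Cl2, −20 → 0 °C
Reagents that add atoms: triisopropylsilyl triflate, CC(C)[Si](OS(=O)(=O)C(F)(F)F)(C(C)C)C(C)C
Why: Exhaustive silylation with silyl triflate and Et3N esterifies the acid and enolises each ketone toward its CH2 group, the known route from cyclohexane-1,2-diones to 2,3-bis(silyloxy)cyclohexa-1,3-dienes, and triisopropylsilyl is chosen so that the ene-diol ether later survives alkoxide.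

Step 6
Reactants: 8 cis diene propargyl ester
Product: 9 tricyclic lactone: bicyclo[2.2.2]octa-2,5-diene with triisopropylsilyloxy groups on C2 and C3, δ-lactone C8–C(=O)–O–CH2–C5 and triisopropylsilyl ester on C7, both carboxyl carbons on the side of the C5=C6 bridge
Conditions: CH2Cl2 (0.01 M), BHT (cat.), 1.2 GPa, 50 °C; kept at or below 0 °C and used crude
Reagents that add atoms: none
Why: Concerted thermal [4+2] cycloaddition of the 2,3-bis(silyloxy)diene (C1=C2–C3=C4) with the tethered alkyne forms C4–C5 and C1–C6; the closest known reactions are intramolecular Diels–Alder reactions of cyclohexa-1,3-dienes that carry the dienophile on the sp3 ring carbon next to the diene and cycloadditions of 2,3-bis(silyloxy)cyclohexa-1,3-dienes with alkynes, run here with the pressure acceleration long used for reluctant Diels–Alder reactions. The bicyclo[2.2.2]octadiene is closed by the cycloaddition itself, and the δ-lactone C8–CO–O–CH2–C5–C4 is closed as the six-membered tether ring through the new C4–C5 bond (type 1 mode). The new stereocentres C1 and C4 follow from the (R) centre C8, whose ester can reach only the diene face on which it stands, so the C5=C6 bridge is built syn to the C8 carboxyl; the three-atom tether can place only its inner alkyne carbon on C4, which fixes the regiochemistry without a catalyst. The step is demanding because the alkyne is unactivated, the ester must take its s-cis form, and the lactone pulls the CH2 group on C5 out of the plane of the C5=C6 bond, so that the adduct is strained and could fragment by retro-[4+2] to a catechol bis(silyl ether) and a maleate if heated. High pressure lowers the barrier of the bond-forming step and disfavours the fragmenting one, so the reaction should run near 50 °C, and the adduct is taken cold into step 7, where opening of the lactone releases the strain.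

Step 7
Reactants: 9 tricyclic lactone
Product: 11 hydroxy acid with C5–CH2OH; C7–CO2H on the side of the C5=C6 bridge; C8 4-methoxybenzyl ester on the side of the C2=C3 bridge, via cis-hydroxy ester 10 (not isolated)
Conditions: 4-MeOC6H4CH2OH (6 equiv), NaH (3 equiv), THF, −40 °C → rt; aq. NH4Cl
Reagents that add atoms: 4-methoxybenzyl alcohol (as its sodium alkoxide), COc1ccc(CO)cc1
Why: Alkoxide transesterification opens the strained lactone to the PMB ester, the same alkoxide removes the silyl ester by attack at silicon, and base-mediated epimerisation α to the C8 ester then moves it trans to the C7 carboxylate, where relactonisation is impossible, while C7 is protected from enolisation as its carboxylate.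

Step 8
Reactants: 11 hydroxy acid
Product: 13 C5–CH2OSiEt3 ether of 11 with free C7 carboxylic acid, via bis(triethylsilyl) compound 12 (not isolated)
Conditions: Et3SiCl (2.5 equiv), imidazole, CH2Cl2, 0 °C; then THF/pH 7 buffer
Reagents that add atoms: chlorotriethylsilane, CC[Si](Cl)(CC)CC
Why: Silylation of both the alcohol and the acid followed by selective hydrolysis of the far more labile silyl ester on aqueous work-up leaves only the primary silyl ether.

Step 9
Reactants: 13 silyl ether acid
Product: 14 N-(acyloxy)phthalimide (redox-active ester) of the C7 acid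
Conditions: N-hydroxyphthalimide, iPrN=C=NiPr, DMAP (cat.), CH2Cl2, rt
Reagents that add atoms: N-hydroxyphthalimide, O=C1N(O)C(=O)c2ccccc12
Why: Carbodiimide esterification with N-hydroxyphthalimide gives the redox-active ester needed for decarboxylative cross-coupling without touching any stereocentre.

Step 10
Reactants: 15 4-bromocatechol
Product: 16 4-bromo-1,2-bis(4-methoxybenzyloxy)benzene
Conditions: 4-MeOC6H4CH2Cl (2.2 equiv), K2CO3, DMF, rt
Reagents that add atoms: 4-methoxybenzyl chloride, COc1ccc(CCl)cc1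
Why: Williamson etherification of both phenols gives a catechol protecting group that survives organometallic steps and is removed by acid at the end.

Step 11
Reactants: 16 aryl bromide
Product: 18 [3,4-bis(4-methoxybenzyloxy)phenyl]zinc chloride (THF solution containing LiCl), via aryllithium 17 (not isolated)
Conditions: n-BuLi, THF, −78 °C; then ZnCl2 (THF), −78 °C → rt
Reagents that add atoms: zinc chloride, Cl[Zn]Cl
Why: Bromine–lithium exchange followed by transmetalation to zinc gives the arylzinc halide used in nickel-catalysed decarboxylative arylation.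

Step 12
Reactants: 14 redox-active ester; 18 arylzinc chloride
Product: 19 C7-aryl compound: 3,4-bis(4-methoxybenzyloxy)phenyl on C7 on the side of the C5=C6 bridge, trans to the C8 PMB ester; C5–CH2OSiEt3
Conditions: NiCl2·glyme (20 mol %), 4,4'-di-tert-butyl-2,2'-bipyridine (40 mol %), 18 (3 equiv), THF/DMF, 0 °C → rt
Reagents that add atoms: none
Why: Nickel-catalysed decarboxylative Negishi-type arylation of a secondary redox-active ester releases CO2 and a C7 radical, which the aryl–nickel species should capture on the face away from the C8 ester and the C2 silyloxy group, setting C7 trans to C8.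

Step 13
Reactants: 19 silyl ether
Product: 20 allylic alcohol (C5–CH2OH)
Conditions: HF·pyridine, pyridine, THF, 0 °C
Reagents that add atoms: none
Why: Buffered fluoride cleaves the unhindered primary triethylsilyl ether much faster than the hindered tetrasubstituted triisopropylsilyl enol ethers.

Step 14
Reactants: 20 allylic alcohol
Product: 21 enal (C5–CHO conjugated with C5=C6)
Conditions: MnO2, CH2Cl2, rt
Reagents that add atoms: none
Why: MnO2 oxidises allylic alcohols selectively to enals under neutral conditions that leave silyl enol ethers, PMB groups and the ester alone.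

Step 15
Reactants: 22 (R)-danshensu
Product: 23 4-methoxybenzyl (R)-3-[3,4-bis(4-methoxybenzyloxy)phenyl]-2-hydroxypropanoate
Conditions: 4-MeOC6H4CH2Cl (3.3 equiv), K2CO3, Bu4NI (cat.), DMF, rt
Reagents that add atoms: 4-methoxybenzyl chloride, COc1ccc(CCl)cc1
Why: Carbonate-mediated alkylation takes the carboxylate and the two phenoxides but not the aliphatic hydroxyl, and the stereocentre is not involved.

Step 16
Reactants: 23 protected danshensu; 24 diethylphosphonoacetic acid
Product: 25 diethylphosphonoacetate of 23 (ester at the secondary hydroxyl, (R) retained)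
Conditions: EDC·HCl, DMAP (cat.), CH2Cl2, 0 °C → rt
Reagents that add atoms: none
Why: Carbodiimide (Steglich-type) esterification of the secondary alcohol gives the phosphonoacetate without touching the adjacent stereocentre.

Step 17
Reactants: 21 enal; 25 phosphonoacetate
Product: 26 (E)-dienoate: C5–CH=CH–C(=O)O– ester of protected danshensu, ene-diol bis(triisopropylsilyl ether) intact
Conditions: LiCl, DBU, MeCN, 0 °C → rt
Reagents that add atoms: none
Why: Horner–Wadsworth–Emmons olefination under Masamune–Roush conditions is E-selective and mild enough to leave the α-acyloxy ester stereocentre intact.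

Step 18
Reactants: 26 dienoate
Product: 27 hexakis(4-methoxybenzyl)-protected yunnaneic acid C (2,3-dione)
Conditions: Br2 (1.0 equiv), CH2Cl2, −78 °C; aq. NaHCO3/Na2S2O3
Reagents that add atoms: none
Why: Bromine oxidation of the 1,2-bis(silyloxy)alkene, as in step 4, unveils the non-enolisable bridged 1,2-dione, the ene-diol ether reacting at −78 °C far faster than the alkoxyarenes or the electron-poor dienoate.

Step 19
Reactants: 27 protected dione
Product: 28 yunnaneic acid C
Conditions: CF3CO2H/CH2Cl2 (1:4), C6HMe5 (30 equiv), 0 °C → rt, in the dark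
Reagents that add atoms: none
Why: Acidolysis cleaves the two PMB esters and four aryl PMB ethers in one operation, pentamethylbenzene traps the benzyl cations so the free catechols are not C-alkylated, and the absence of base spares the 1,2-dione and the ester linkage.

## Compound list

1 | 2,3-butanedione | CC(=O)C(C)=O | starting material
2 | 2,3-bis(tert-butyldimethylsilyloxy)buta-1,3-diene | C=C(O[Si](C)(C)C(C)(C)C)C(=C)O[Si](C)(C)C(C)(C)C | intermediate
3 | maleic anhydride | O=C1OC(=O)C=C1 | starting material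
4 | meso-cis-4,5-bis(tert-butyldimethylsilyloxy)cyclohex-4-ene-1,2-dicarboxylic anhydride | O=C1OC(=O)[C@H]2CC(O[Si](C)(C)C(C)(C)C)=C(O[Si](C)(C)C(C)(C)C)C[C@@H]12 | intermediate
5 | propargyl alcohol | C#CCO | starting material
6 | (1S,2R)-4,5-bis(tert-butyldimethylsilyloxy)-2-(prop-2-ynyloxycarbonyl)cyclohex-4-ene-1-carboxylic acid | C#CCOC(=O)[C@@H]1CC(O[Si](C)(C)C(C)(C)C)=C(O[Si](C)(C)C(C)(C)C)C[C@@H]1C(=O)O | intermediate
7 | (1S,2R)-4,5-dioxo-2-(prop-2-ynyloxycarbonyl)cyclohexane-1-carboxylic acid | C#CCOC(=O)[C@@H]1CC(=O)C(=O)C[C@@H]1C(=O)O | intermediate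
8 | 1-prop-2-ynyl 2-triisopropylsilyl (1R,2S)-4,5-bis(triisopropylsilyloxy)cyclohexa-3,5-diene-1,2-dicarboxylate | C#CCOC(=O)[C@@H]1C=C(O[Si](C(C)C)(C(C)C)C(C)C)C(O[Si](C(C)C)(C(C)C)C(C)C)=C[C@@H]1C(=O)O[Si](C(C)C)(C(C)C)C(C)C | intermediate
9 | tricyclic lactone (bicyclo[2.2.2]octa-2,5-diene; C2, C3 OTIPS; lactone C8–CO–O–CH2–C5; C7 TIPS ester syn to the C5=C6 bridge) | O=C3OCC1=C[C@H]2C(O[Si](C(C)C)(C(C)C)C(C)C)=C(O[Si](C(C)C)(C(C)C)C(C)C)[C@@H]1[C@@H]3[C@H]2C(=O)O[Si](C(C)C)(C(C)C)C(C)C | intermediate
10 | cis-hydroxy ester (C8 PMB ester still syn to the C5=C6 bridge; C7 acid; not isolated) | OCC1=C[C@H]2C(O[Si](C(C)C)(C(C)C)C(C)C)=C(O[Si](C(C)C)(C(C)C)C(C)C)[C@@H]1[C@@H](C(=O)OCc3ccc(OC)cc3)[C@H]2C(=O)O | intermediate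
11 | hydroxy acid (C8 PMB ester syn to the C2=C3 bridge, trans to C7 acid; C5–CH2OH) | OCC1=C[C@H]2C(O[Si](C(C)C)(C(C)C)C(C)C)=C(O[Si](C(C)C)(C(C)C)C(C)C)[C@@H]1[C@H](C(=O)OCc3ccc(OC)cc3)[C@H]2C(=O)O | intermediate
12 | bis(triethylsilyl) compound (silyl ether and silyl ester of 11; not isolated) | CC[Si](CC)(CC)OCC1=C[C@H]2C(O[Si](C(C)C)(C(C)C)C(C)C)=C(O[Si](C(C)C)(C(C)C)C(C)C)[C@@H]1[C@H](C(=O)OCc3ccc(OC)cc3)[C@H]2C(=O)O[Si](CC)(CC)CC | intermediate
13 | triethylsilyl ether acid | CC[Si](CC)(CC)OCC1=C[C@H]2C(O[Si](C(C)C)(C(C)C)C(C)C)=C(O[Si](C(C)C)(C(C)C)C(C)C)[C@@H]1[C@H](C(=O)OCc3ccc(OC)cc3)[C@H]2C(=O)O | intermediate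
14 | N-(acyloxy)phthalimide of 13 | CC[Si](CC)(CC)OCC1=C[C@H]2C(O[Si](C(C)C)(C(C)C)C(C)C)=C(O[Si](C(C)C)(C(C)C)C(C)C)[C@@H]1[C@H](C(=O)OCc3ccc(OC)cc3)[C@H]2C(=O)ON4C(=O)c5ccccc5C4=O | intermediate
15 | 4-bromocatechol | Oc1ccc(Br)cc1O | starting material
16 | 4-bromo-1,2-bis(4-methoxybenzyloxy)benzene | COc1ccc(COc2ccc(Br)cc2OCc3ccc(OC)cc3)cc1 | intermediate
17 | [3,4-bis(4-methoxybenzyloxy)phenyl]lithium (not isolated) | COc1ccc(COc2ccc([Li])cc2OCc3ccc(OC)cc3)cc1 | intermediate
18 | [3,4-bis(4-methoxybenzyloxy)phenyl]zinc chloride | COc1ccc(COc2ccc([Zn]Cl)cc2OCc3ccc(OC)cc3)cc1 | intermediate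
19 | C7-aryl triethylsilyl ether (aryl syn to the C5=C6 bridge, trans to C8 PMB ester) | CC[Si](CC)(CC)OCC1=C[C@H]2C(O[Si](C(C)C)(C(C)C)C(C)C)=C(O[Si](C(C)C)(C(C)C)C(C)C)[C@@H]1[C@H](C(=O)OCc3ccc(OC)cc3)[C@H]2c4ccc(OCc5ccc(OC)cc5)c(OCc6ccc(OC)cc6)c4 | intermediate
20 | C7-aryl allylic alcohol | OCC1=C[C@H]2C(O[Si](C(C)C)(C(C)C)C(C)C)=C(O[Si](C(C)C)(C(C)C)C(C)C)[C@@H]1[C@H](C(=O)OCc3ccc(OC)cc3)[C@H]2c4ccc(OCc5ccc(OC)cc5)c(OCc6ccc(OC)cc6)c4 | intermediate
21 | C7-aryl enal | O=CC1=C[C@H]2C(O[Si](C(C)C)(C(C)C)C(C)C)=C(O[Si](C(C)C)(C(C)C)C(C)C)[C@@H]1[C@H](C(=O)OCc3ccc(OC)cc3)[C@H]2c4ccc(OCc5ccc(OC)cc5)c(OCc6ccc(OC)cc6)c4 | intermediate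
22 | (R)-danshensu | O[C@H](Cc1ccc(O)c(O)c1)C(=O)O | starting material
23 | 4-methoxybenzyl (R)-3-[3,4-bis(4-methoxybenzyloxy)phenyl]-2-hydroxypropanoate | O[C@H](Cc1ccc(OCc2ccc(OC)cc2)c(OCc3ccc(OC)cc3)c1)C(=O)OCc1ccc(OC)cc1 | intermediate
24 | diethylphosphonoacetic acid | CCOP(=O)(OCC)CC(=O)O | starting material
25 | diethylphosphonoacetate of 23 | CCOP(=O)(OCC)CC(=O)O[C@H](Cc1ccc(OCc2ccc(OC)cc2)c(OCc3ccc(OC)cc3)c1)C(=O)OCc1ccc(OC)cc1 | intermediate
26 | (E)-dienoate with ene-diol bis(triisopropylsilyl ether) | O=C(/C=C/C1=C[C@H]2C(O[Si](C(C)C)(C(C)C)C(C)C)=C(O[Si](C(C)C)(C(C)C)C(C)C)[C@@H]1[C@H](C(=O)OCc3ccc(OC)cc3)[C@H]2c4ccc(OCc5ccc(OC)cc5)c(OCc6ccc(OC)cc6)c4)O[C@H](Cc7ccc(OCc8ccc(OC)cc8)c(OCc9ccc(OC)cc9)c7)C(=O)OCc1ccc(OC)cc1 | intermediate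
27 | hexakis(4-methoxybenzyl)-protected yunnaneic acid C | O=C(/C=C/C1=C[C@H]2C(=O)C(=O)[C@@H]1[C@H](C(=O)OCc3ccc(OC)cc3)[C@H]2c4ccc(OCc5ccc(OC)cc5)c(OCc6ccc(OC)cc6)c4)O[C@H](Cc7ccc(OCc8ccc(OC)cc8)c(OCc9ccc(OC)cc9)c7)C(=O)OCc1ccc(OC)cc1 | intermediate
28 | yunnaneic acid C | O=C(/C=C/C1=C[C@H]2C(=O)C(=O)[C@@H]1[C@H](C(=O)O)[C@H]2c1ccc(O)c(O)c1)O[C@H](Cc1ccc(O)c(O)c1)C(=O)O | target

## Step count and risks

Total: 19 steps. Longest linear sequence: 15 steps (steps 1–9, 12–14, 17–19).

**Step 6 (key cycloaddition).** The cycloaddition may be too slow even under pressure, because the alkyne is unactivated, the ester must turn s-cis and the forming lactone bends the C5 substituent out of the alkene plane. On forcing, the adduct may fragment by retro-[4+2] to an aromatic catechol ether.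

The fallback sets out from anhydride 4 and comes back at hydroxy acid 11; it uses an alkene dienophile and introduces the C5=C6 bond later.
- Quinine-mediated opening of 4 with allyl alcohol in place of 5 should give the allyl hemiester F1.
- Br2 as in step 4 should give the dione acid F2, and iPr3SiOTf/Et3N as in step 5 the allyl diene F3.
- Thermal intramolecular Diels–Alder reaction of F3 (o-dichlorobenzene, about 190 °C, sealed, degassed) should give the saturated tricyclic lactone F4. Its C5 is sp3, so the CH2O group can point at C8 and the lactone is unstrained; with one double bond left in the bicycle no aromatising cycloreversion is open.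
- Sodium 4-methoxybenzyl alkoxide as in step 7 should give, through the cis hydroxy ester F5, the C8-epimerised hydroxy acid F6.
- Dess–Martin periodinane should give the aldehyde acid F7, and Et3SiOTf/Et3N its silyl enol ether silyl ester F8.
- Pd(OAc)2 in MeCN (Saegusa–Ito oxidation, β-hydride loss being possible only toward C6) should give the enal acid F9 after aqueous work-up.
- NaBH4/CeCl3·7H2O (Luche reduction) returns 11.

**Step 12 (decarboxylative arylation).** The C7 radical is homoallylic to both double bonds. It may close onto C6 and reopen to a bicyclo[3.2.1]octadienyl allylic radical before nickel captures it, or be captured on the wrong face.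

The fallback sets out from acid 13 and comes back at 19; it traps the radical much faster and forms the C7–aryl bond by a polar step.
- N-Hydroxypyridine-2-thione and DCC should give the thiohydroxamate (Barton) ester F10.
- Visible-light photolysis of F10 in the presence of excess (PhSe)2, a far faster radical trap than the nickel catalyst, should give the C7 phenyl selenide F11 on the face away from the C8 ester.
- H2O2/pyridine and selenoxide syn-elimination toward the cis C8–H should give the triene ester F12 with C7=C8 conjugated to the PMB ester.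
- The boronic acid F13 is made from aryllithium 17 and B(OiPr)3.
- [Rh(cod)OH]2-catalysed conjugate addition of F13 to F12 (dioxane/H2O, 40 °C) should place the aryl on C7 from the face of the C5=C6 bridge, away from the C2 silyloxy group.
- Any cis ester F14 from kinetic protonation is equilibrated with DBU to the trans ester 19.

**Step 5 (diene formation).** After the first enolisation the proton on the ester-bearing ring carbon is γ to the silyloxy-enone. Deprotonation there would give a conjugated isomer and erase the configuration set in step 3; aromatisation of the dihydrocatechol is a further loss.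

The fallback sets out from anhydride 4 and comes back at diene 8; it builds the diene before the enantio-determining step.
- Br2 on 4 should give the meso dione anhydride F15.
- iPr3SiOTf/Et3N should give the meso diene anhydride F16, at a stage where no stereochemical information can be lost.
- Quinine-mediated opening with propargyl alcohol 5 at −55 °C should give the diene hemiester F17.
- iPr3SiCl/imidazole silylates the acid and returns 8.

## Further compounds

F1 | step 6 | (1S,2R)-4,5-bis(tert-butyldimethylsilyloxy)-2-(prop-2-enyloxycarbonyl)cyclohex-4-ene-1-carboxylic acid | C=CCOC(=O)[C@@H]1CC(O[Si](C)(C)C(C)(C)C)=C(O[Si](C)(C)C(C)(C)C)C[C@@H]1C(=O)O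
F2 | step 6 | (1S,2R)-4,5-dioxo-2-(prop-2-enyloxycarbonyl)cyclohexane-1-carboxylic acid | C=CCOC(=O)[C@@H]1CC(=O)C(=O)C[C@@H]1C(=O)O
F3 | step 6 | 1-prop-2-enyl 2-triisopropylsilyl (1R,2S)-4,5-bis(triisopropylsilyloxy)cyclohexa-3,5-diene-1,2-dicarboxylate | C=CCOC(=O)[C@@H]1C=C(O[Si](C(C)C)(C(C)C)C(C)C)C(O[Si](C(C)C)(C(C)C)C(C)C)=C[C@@H]1C(=O)O[Si](C(C)C)(C(C)C)C(C)C
F4 | step 6 | saturated tricyclic lactone (bicyclo[2.2.2]oct-2-ene; C5–CH2O syn to C8; C7 TIPS ester) | O=C3OC[C@@H]1C[C@H]2C(O[Si](C(C)C)(C(C)C)C(C)C)=C(O[Si](C(C)C)(C(C)C)C(C)C)[C@@H]1[C@@H]3[C@H]2C(=O)O[Si](C(C)C)(C(C)C)C(C)C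
F5 | step 6 | saturated cis hydroxy ester (C8 PMB ester syn to the C5–C6 bridge) | OC[C@@H]1C[C@H]2C(O[Si](C(C)C)(C(C)C)C(C)C)=C(O[Si](C(C)C)(C(C)C)C(C)C)[C@@H]1[C@@H](C(=O)OCc3ccc(OC)cc3)[C@H]2C(=O)O
F6 | step 6 | saturated hydroxy acid (C8 PMB ester trans to C7 acid) | OC[C@@H]1C[C@H]2C(O[Si](C(C)C)(C(C)C)C(C)C)=C(O[Si](C(C)C)(C(C)C)C(C)C)[C@@H]1[C@H](C(=O)OCc3ccc(OC)cc3)[C@H]2C(=O)O
F7 | step 6 | saturated aldehyde acid | O=C[C@@H]1C[C@H]2C(O[Si](C(C)C)(C(C)C)C(C)C)=C(O[Si](C(C)C)(C(C)C)C(C)C)[C@@H]1[C@H](C(=O)OCc3ccc(OC)cc3)[C@H]2C(=O)O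
F8 | step 6 | triethylsilyl enol ether triethylsilyl ester of F7 (enol ether geometry not defined) | CC[Si](CC)(CC)OC=C1C[C@H]2C(O[Si](C(C)C)(C(C)C)C(C)C)=C(O[Si](C(C)C)(C(C)C)C(C)C)[C@@H]1[C@H](C(=O)OCc3ccc(OC)cc3)[C@H]2C(=O)O[Si](CC)(CC)CC
F9 | step 6 | enal acid (C5–CHO, C5=C6, C7 acid) | O=CC1=C[C@H]2C(O[Si](C(C)C)(C(C)C)C(C)C)=C(O[Si](C(C)C)(C(C)C)C(C)C)[C@@H]1[C@H](C(=O)OCc3ccc(OC)cc3)[C@H]2C(=O)O
F10 | step 12 | 2-thioxopyridin-1(2H)-yl (Barton) ester of 13 | CC[Si](CC)(CC)OCC1=C[C@H]2C(O[Si](C(C)C)(C(C)C)C(C)C)=C(O[Si](C(C)C)(C(C)C)C(C)C)[C@@H]1[C@H](C(=O)OCc3ccc(OC)cc3)[C@H]2C(=O)ON4C=CC=CC4=S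
F11 | step 12 | C7 phenyl selenide (selenium syn to the C5=C6 bridge) | CC[Si](CC)(CC)OCC1=C[C@H]2C(O[Si](C(C)C)(C(C)C)C(C)C)=C(O[Si](C(C)C)(C(C)C)C(C)C)[C@@H]1[C@H](C(=O)OCc3ccc(OC)cc3)[C@H]2[Se]c4ccccc4
F12 | step 12 | triene ester (bicyclo[2.2.2]octa-2,5,7-triene, C8 PMB ester) | CC[Si](CC)(CC)OCC1=C[C@H]2C(O[Si](C(C)C)(C(C)C)C(C)C)=C(O[Si](C(C)C)(C(C)C)C(C)C)[C@@H]1C(C(=O)OCc3ccc(OC)cc3)=C2
F13 | step 12 | [3,4-bis(4-methoxybenzyloxy)phenyl]boronic acid | OB(O)c1ccc(OCc2ccc(OC)cc2)c(OCc3ccc(OC)cc3)c1
F14 | step 12 | C8 epimer of 19 (aryl and PMB ester cis) | CC[Si](CC)(CC)OCC1=C[C@H]2C(O[Si](C(C)C)(C(C)C)C(C)C)=C(O[Si](C(C)C)(C(C)C)C(C)C)[C@@H]1[C@@H](C(=O)OCc3ccc(OC)cc3)[C@H]2c4ccc(OCc5ccc(OC)cc5)c(OCc6ccc(OC)cc6)c4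
F15 | step 5 | meso-cis-4,5-dioxocyclohexane-1,2-dicarboxylic anhydride | O=C1OC(=O)[C@H]2CC(=O)C(=O)C[C@@H]12
F16 | step 5 | meso-cis-4,5-bis(triisopropylsilyloxy)cyclohexa-3,5-diene-1,2-dicarboxylic anhydride | O=C1OC(=O)[C@H]2C=C(O[Si](C(C)C)(C(C)C)C(C)C)C(O[Si](C(C)C)(C(C)C)C(C)C)=C[C@@H]12
F17 | step 5 | (1S,2R)-2-(prop-2-ynyloxycarbonyl)-4,5-bis(triisopropylsilyloxy)cyclohexa-3,5-diene-1-carboxylic acid | C#CCOC(=O)[C@@H]1C=C(O[Si](C(C)C)(C(C)C)C(C)C)C(O[Si](C(C)C)(C(C)C)C(C)C)=C[C@@H]1C(=O)O
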